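**Retrosynthetic overview**
1. Numbering: lactone ring O1, C2(=O), C3=C4, C5, C6; side chain C1'–C15' counted from C6 (C6/C2' anti, C2'/C4' syn, C4'/C6' anti). Key disconnection: the cis C3=C4 bond, closed by ring-closing metathesis of acrylate 13.
2. Enabling feature: C3=C4 lies in a six-membered ring between the acyl carbon C2 on O1 and the CH2 (C5) next to carbinol C6, so opening it gives an ester-tethered 1,7-diene (acrylate on O1 plus allyl on C6).
3. Stereocenters: C6' by catalytic asymmetric allylation of decanal (the only one set by an external chiral source); C2' and C4' together in one flask by a 1,5-anti boron aldol and syn reduction; C6 by 1,3-anti allylation of aldehyde 11.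
4. Ring order: temporary 1,3-dioxane (acetonide over the syn C2'/C4' diol, step 5), then the 5,6-dihydro-2H-pyran-2-one (step 10); the dioxane and the PMB ether come off in step 11.

Key step: step 10

Remark: the CIP descriptors of the dioxane carbons change between intermediates because substituent priorities change; the spatial arrangement is the same throughout.

**Step 1**
Reactants: 1 decanal
Product: 2 (4R)-tridec-1-en-4-ol
Conditions: allylSnBu3, (S)-BINOL (10 mol%), Ti(OiPr)4 (10 mol%), 4 Å MS, CH2Cl2, −20 °C; aq. NaHCO3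
Reagents that add atoms: allyltributylstannane, C=CC[Sn](CCCC)(CCCC)CCCC
Why: Keck asymmetric allylation, in which the chiral (S)-BINOL–titanium Lewis acid should direct allyl transfer to the Si face of the aldehyde and set C6' as (R).

**Step 2**
Reactants: 2 (4R)-tridec-1-en-4-ol
Product: 3 (4R)-4-[(4-methoxybenzyl)oxy]tridec-1-ene
Conditions: NaH, PMBCl, Bu4NI (cat.), THF/DMF, 0 °C → rt
Reagents that add atoms: 4-methoxybenzyl chloride, COc1ccc(CCl)cc1
Why: Williamson etherification of the sodium alkoxide; the PMB ether is the β-alkoxy group needed later for 1,5-anti induction and the stereocenter is not touched.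

**Step 3**
Reactants: 3 (4R)-4-[(4-methoxybenzyl)oxy]tridec-1-ene
Product: 4 (4R)-4-[(4-methoxybenzyl)oxy]tridecan-2-one
Conditions: PdCl2 (10 mol%), CuCl (1 equiv), O2 (1 atm), DMF/H2O 7:1, rt
Reagents that add atoms: water, O
Why: Tsuji–Wacker oxidation, in which Markovnikov hydroxypalladation of the terminal alkene by divalent palladium and β-hydride elimination should give the methyl ketone while CuCl/O2 turns the catalyst over.

**Step 4**
Reactants: 4 (4R)-4-[(4-methoxybenzyl)oxy]tridecan-2-one; 5 3-[(tert-butyldimethylsilyl)oxy]propanal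
Product: 8 (3R,5R,7R)-1-[(tert-butyldimethylsilyl)oxy]-7-[(4-methoxybenzyl)oxy]hexadecane-3,5-diol, via boron enolate 6 (not isolated), via boron aldolate 7 (not isolated)
Conditions: c-Hex2BCl, Et3N, Et2O, 0 °C; 5, −78 → −20 °C; LiBH4, −78 °C; H2O2, MeOH, pH 7 buffer, 0 °C
Reagents that add atoms: none
Why: Boron-mediated aldol addition of the kinetic methyl-side enolate, whose β-PMB-oxy stereocenter should induce the new carbinol C2' 1,5-anti, followed by external hydride delivery to the six-membered boron aldolate chelate, which should give the 1,3-syn diol and so set C4' in the same operation.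

**Step 5**
Reactants: 8 (3R,5R,7R)-1-[(tert-butyldimethylsilyl)oxy]-7-[(4-methoxybenzyl)oxy]hexadecane-3,5-diol
Product: 9 tert-butyl{2-[(4R,6S)-6-{(2R)-2-[(4-methoxybenzyl)oxy]undecyl}-2,2-dimethyl-1,3-dioxan-4-yl]ethoxy}dimethylsilane
Conditions: Me2C(OMe)2, PPTS (cat.), CH2Cl2, rt
Reagents that add atoms: 2,2-dimethoxypropane, COC(C)(C)OC
Why: Acid-catalysed transketalisation; the syn-1,3-diol should close readily to a chair 1,3-dioxane with both side chains equatorial, masking O–C2' and O–C4' as a temporary ring.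

**Step 6**
Reactants: 9 tert-butyl{2-[(4R,6S)-6-{(2R)-2-[(4-methoxybenzyl)oxy]undecyl}-2,2-dimethyl-1,3-dioxan-4-yl]ethoxy}dimethylsilane
Product: 10 2-[(4R,6S)-6-{(2R)-2-[(4-methoxybenzyl)oxy]undecyl}-2,2-dimethyl-1,3-dioxan-4-yl]ethan-1-ol
Conditions: Bu4NF, THF, 0 °C → rt
Reagents that add atoms: none
Why: Fluoride-mediated cleavage of the primary silyl ether, to which the PMB ether and the acetonide are inert.

**Step 7**
Reactants: 10 2-[(4R,6S)-6-{(2R)-2-[(4-methoxybenzyl)oxy]undecyl}-2,2-dimethyl-1,3-dioxan-4-yl]ethan-1-ol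
Product: 11 2-[(4S,6S)-6-{(2R)-2-[(4-methoxybenzyl)oxy]undecyl}-2,2-dimethyl-1,3-dioxan-4-yl]acetaldehyde
Conditions: TEMPO (10 mol%), PhI(OAc)2, CH2Cl2, rt
Reagents that add atoms: none
Why: Oxoammonium (TEMPO/PhI(OAc)2) oxidation of the primary alcohol, which should stop at the aldehyde without touching the PMB ether or the acetonide.

**Step 8**
Reactants: 11 2-[(4S,6S)-6-{(2R)-2-[(4-methoxybenzyl)oxy]undecyl}-2,2-dimethyl-1,3-dioxan-4-yl]acetaldehyde
Product: 12 (2S)-1-[(4R,6S)-6-{(2R)-2-[(4-methoxybenzyl)oxy]undecyl}-2,2-dimethyl-1,3-dioxan-4-yl]pent-4-en-2-ol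
Conditions: allylSiMe3, BF3·OEt2, CH2Cl2, −78 °C; aq. NaHCO3
Reagents that add atoms: allyltrimethylsilane, C=CC[Si](C)(C)C
Why: Hosomi–Sakurai allylation through an open transition state in which the BF3-bound aldehyde takes the dipole-minimised conformation relative to the β-C–O bond of the dioxane (1,3-anti polar model), so the allylsilane should add to set C6 anti to C2'.

**Step 9**
Reactants: 12 (2S)-1-[(4R,6S)-6-{(2R)-2-[(4-methoxybenzyl)oxy]undecyl}-2,2-dimethyl-1,3-dioxan-4-yl]pent-4-en-2-ol
Product: 13 (2S)-1-[(4S,6S)-6-{(2R)-2-[(4-methoxybenzyl)oxy]undecyl}-2,2-dimethyl-1,3-dioxan-4-yl]pent-4-en-2-yl prop-2-enoate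
Conditions: acryloyl chloride, Et3N, DMAP (cat.), CH2Cl2, −20 → 0 °C
Reagents that add atoms: acryloyl chloride, C=CC(=O)Cl
Why: DMAP-catalysed acylation of the only free hydroxyl group, which installs O1–C2–C3 of the lactone as an acrylate ester.

**Step 10**
Reactants: 13 (2S)-1-[(4S,6S)-6-{(2R)-2-[(4-methoxybenzyl)oxy]undecyl}-2,2-dimethyl-1,3-dioxan-4-yl]pent-4-en-2-yl prop-2-enoate
Product: 14 (6S)-6-{[(4S,6S)-6-{(2R)-2-[(4-methoxybenzyl)oxy]undecyl}-2,2-dimethyl-1,3-dioxan-4-yl]methyl}-5,6-dihydro-2H-pyran-2-one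
Conditions: second-generation Grubbs catalyst, RuCl2(=CHPh)(H2IMes)(PCy3) (5 mol%), CH2Cl2 (0.005 M), 40 °C
Reagents that add atoms: none
Why: Ring-closing olefin metathesis: the ruthenium benzylidene should initiate on the unhindered allyl terminus (C4=CH2), the new alkylidene undergoes intramolecular [2+2] cycloaddition with the acrylate C3=CH2, and cycloreversion releases ethene and forms the C3=C4 bond. The closest known reaction type is the ring-closing metathesis of acrylates of homoallylic alcohols to 6-substituted 5,6-dihydro-2H-pyran-2-ones with second-generation ruthenium carbenes. The one ring closed, the dihydropyranone (O1, C2, C3, C4, C5, C6), forms as a six-membered ring from a 1,7-diene tethered through the ester O1–C2, and this ring size allows only the cis C3=C4 geometry. No stereocenter is created; C6, C2', C4' and C6' are remote from the reacting alkenes and should be carried through unchanged. The step needs cyclisation to win over dimerisation and the catalyst to turn over despite the ester carbonyl; this is secured by high dilution, by loss of ethene, and by a substrate with no other alkene and no free hydroxyl (the acetonide ties up O–C2' and O–C4', the PMB ether O–C6').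

**Step 11**
Reactants: 14 (6S)-6-{[(4S,6S)-6-{(2R)-2-[(4-methoxybenzyl)oxy]undecyl}-2,2-dimethyl-1,3-dioxan-4-yl]methyl}-5,6-dihydro-2H-pyran-2-one
Product: 15 (6S)-6-[(2S,4S,6R)-2,4,6-trihydroxypentadecyl]-5,6-dihydro-2H-pyran-2-one
Conditions: TFA/H2O 9:1, anisole, CH2Cl2, 0 °C → rt
Reagents that add atoms: none
Why: Acidolysis in which TFA ionises the PMB ether (the benzylic cation is trapped by anisole) and hydrolyses the acetonide, while the unsaturated lactone and all four stereocenters should be unaffected.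

**Compound list**
1 | decanal | CCCCCCCCCC=O | starting material
2 | (4R)-tridec-1-en-4-ol | CCCCCCCCC[C@@H](O)CC=C | intermediate
3 | (4R)-4-[(4-methoxybenzyl)oxy]tridec-1-ene | CCCCCCCCC[C@@H](OCc1ccc(OC)cc1)CC=C | intermediate
4 | (4R)-4-[(4-methoxybenzyl)oxy]tridecan-2-one | CCCCCCCCC[C@@H](OCc1ccc(OC)cc1)CC(C)=O | intermediate
5 | 3-[(tert-butyldimethylsilyl)oxy]propanal | O=CCCO[Si](C)(C)C(C)(C)C | starting material
6 | boron enolate, (4R)-2-[(dicyclohexylboranyl)oxy]-4-[(4-methoxybenzyl)oxy]tridec-1-ene | CCCCCCCCC[C@@H](OCc1ccc(OC)cc1)CC(=C)OB(C2CCCCC2)C2CCCCC2 | intermediate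
7 | boron aldolate, (3R,7R)-1-[(tert-butyldimethylsilyl)oxy]-3-[(dicyclohexylboranyl)oxy]-7-[(4-methoxybenzyl)oxy]hexadecan-5-one | CCCCCCCCC[C@@H](OCc1ccc(OC)cc1)CC(=O)C[C@H](OB(C2CCCCC2)C2CCCCC2)CCO[Si](C)(C)C(C)(C)C | intermediate
8 | (3R,5R,7R)-1-[(tert-butyldimethylsilyl)oxy]-7-[(4-methoxybenzyl)oxy]hexadecane-3,5-diol | CCCCCCCCC[C@@H](OCc1ccc(OC)cc1)C[C@H](O)C[C@H](O)CCO[Si](C)(C)C(C)(C)C | intermediate
9 | tert-butyl{2-[(4R,6S)-6-{(2R)-2-[(4-methoxybenzyl)oxy]undecyl}-2,2-dimethyl-1,3-dioxan-4-yl]ethoxy}dimethylsilane | CCCCCCCCC[C@@H](OCc1ccc(OC)cc1)C[C@H](OC(C)(C)O2)C[C@H]2CCO[Si](C)(C)C(C)(C)C | intermediate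
10 | 2-[(4R,6S)-6-{(2R)-2-[(4-methoxybenzyl)oxy]undecyl}-2,2-dimethyl-1,3-dioxan-4-yl]ethan-1-ol | CCCCCCCCC[C@@H](OCc1ccc(OC)cc1)C[C@H](OC(C)(C)O2)C[C@H]2CCO | intermediate
11 | 2-[(4S,6S)-6-{(2R)-2-[(4-methoxybenzyl)oxy]undecyl}-2,2-dimethyl-1,3-dioxan-4-yl]acetaldehyde | CCCCCCCCC[C@@H](OCc1ccc(OC)cc1)C[C@H](OC(C)(C)O2)C[C@H]2CC=O | intermediate
12 | (2S)-1-[(4R,6S)-6-{(2R)-2-[(4-methoxybenzyl)oxy]undecyl}-2,2-dimethyl-1,3-dioxan-4-yl]pent-4-en-2-ol | CCCCCCCCC[C@@H](OCc1ccc(OC)cc1)C[C@H](OC(C)(C)O2)C[C@H]2C[C@@H](O)CC=C | intermediate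
13 | (2S)-1-[(4S,6S)-6-{(2R)-2-[(4-methoxybenzyl)oxy]undecyl}-2,2-dimethyl-1,3-dioxan-4-yl]pent-4-en-2-yl prop-2-enoate | CCCCCCCCC[C@@H](OCc1ccc(OC)cc1)C[C@H](OC(C)(C)O2)C[C@H]2C[C@@H](OC(=O)C=C)CC=C | intermediate
14 | (6S)-6-{[(4S,6S)-6-{(2R)-2-[(4-methoxybenzyl)oxy]undecyl}-2,2-dimethyl-1,3-dioxan-4-yl]methyl}-5,6-dihydro-2H-pyran-2-one | CCCCCCCCC[C@@H](OCc1ccc(OC)cc1)C[C@H](OC(C)(C)O2)C[C@H]2C[C@@H]3CC=CC(=O)O3 | intermediate
15 | (6S)-6-[(2S,4S,6R)-2,4,6-trihydroxypentadecyl]-5,6-dihydro-2H-pyran-2-one | CCCCCCCCC[C@@H](O)C[C@H](O)C[C@H](O)C[C@@H]1CC=CC(=O)O1 | target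

**Totals**
Total step count: 11. Longest linear sequence: 11 steps (from decanal 1).

**Steps most likely to fail**

Step 8. The facial selectivity may be poor, because induction from a β-oxygen locked in the dioxane can be modest, and the Lewis acid may also start to open the acetonide. The fallback sets out from 11 and comes back at 12: the allyl group is delivered under catalyst control by a Keck allylation (allylSnBu3, (S)-BINOL/Ti(OiPr)4, 4 Å MS, CH2Cl2, −20 °C). The catalyst preference (Si face) and the 1,3-anti substrate preference point the same way, and no strong Lewis acid is present. No new compound is formed on this way (F0).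

Step 4. The 1,5-anti induction may erode during the long aldol addition, or the in-flask hydride reduction may run partly outside the boron chelate, so that diastereomeric diols build up and cannot be corrected. The fallback sets out from 4 and 5 and comes back at 8, with the two stereocenters set in two separately controlled operations. The aldol is run with Bu2BOTf/iPr2NEt (Et2O, −78 °C) and worked up oxidatively to isolate and purify the aldol adduct (3R,7R)-1-[(tert-butyldimethylsilyl)oxy]-3-hydroxy-7-[(4-methoxybenzyl)oxy]hexadecan-5-one F1. This is then reduced under Narasaka–Prasad conditions (Et2BOMe, NaBH4, THF/MeOH, −78 °C), where an external diethylboron chelate enforces syn delivery, to give 8.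

Step 11. In a single acid treatment the PMB cation may re-alkylate the free hydroxyl groups, trifluoroacetates may form, or one of the two protecting groups may cleave incompletely. The fallback sets out from 14 and comes back at 15 by orthogonal, stepwise unmasking. Oxidative cleavage of the PMB ether (DDQ, CH2Cl2/pH 7 buffer, 0 °C) should give (6S)-6-{[(4S,6S)-6-[(2R)-2-hydroxyundecyl]-2,2-dimethyl-1,3-dioxan-4-yl]methyl}-5,6-dihydro-2H-pyran-2-one F2. Mild hydrolysis of the acetonide (AcOH/H2O 4:1, 40 °C) then gives 15.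

**Further compounds**
F1 | step 4 | (3R,7R)-1-[(tert-butyldimethylsilyl)oxy]-3-hydroxy-7-[(4-methoxybenzyl)oxy]hexadecan-5-one | CCCCCCCCC[C@@H](OCc1ccc(OC)cc1)CC(=O)C[C@H](O)CCO[Si](C)(C)C(C)(C)C
F0 | step 8 | none | none
F2 | step 11 | (6S)-6-{[(4S,6S)-6-[(2R)-2-hydroxyundecyl]-2,2-dimethyl-1,3-dioxan-4-yl]methyl}-5,6-dihydro-2H-pyran-2-one | CCCCCCCCC[C@@H](O)C[C@H](OC(C)(C)O1)C[C@H]1C[C@@H]2CC=CC(=O)O2
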